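(The earlier runs and the new flask are calculated with made-up constants; noise was put on by code.)

Partner B works like a budget in a closed flask: what the substrate and any other taker draw from it can't exceed the charge, and whatever isn't drawn stays in the flask.

| setting | grey | amber | Monday's | Saturday's | Wednesday's |
|---|---|---|---|---|---|
| substrate | 0.061 M | 0.061 M | 0.061 M | 0.061 M | 0.061 M |
| partner A | 0.0427 M | 0.0427 M | 0.0427 M | 0.0427 M | 0.0427 M |
| partner B | 0.049 M | 0.18 M | 0.0600 M | 0.150 M | 0.250 M |
| remark | run made earlier | run made earlier |  |  |  |
| time |  |  | 6.0 min | 6.0 min | 6.0 min |

| run | time / min | target / % | substrate / % |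
|---|---|---|---|
| grey | 0.250 | 0.7 | 77.9 |
| grey | 0.417 | 1.6 | 67.2 |
| grey | 0.833 | 0 | 53.7 |
| grey | 1.50 | 1.3 | 43.7 |
| grey | 3.00 | 5.7 | 38.3 |
| amber | 0.250 | 0 | 40.4 |
| amber | 0.833 | 4.6 | 5.8 |
| amber | 1.33 | 8.0 | 2.7 |
| amber | 2.00 | 11.8 | 0.9 |
| amber | 3.00 | 14.7 | 0 |

(each reading ± 1 percentage point)

- the numbers in the tables scatter by 1 percentage point (one standard deviation)
- "hardly changes" means that all values lie within two and a half points (for a concentration: within two and a half percent of the largest)

- amount of target at the end, in percent of the substrate charged for Monday's, Saturday's, Wednesday's, in this order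
- how the row runs (falls, then rises / rises, then falls / rises all the way / falls all the way / hardly changes)

I test each input of that budget before I reckon it. I can be loose about the rate of the substrate step: amber's substrate reads 40.4% at 0.250 min, a time constant of 0.276 min. Scaled to Monday's lower partner B charge, that is 0.828 min, and even an error of a factor 2 keeps it shorter than the 6.0 min of the new flasks. The substrate charge enters the budget one for one, if each substrate costs one partner B.

Partner A's charge may matter just as much. Grey's substrate stands at 38.3% after 3.00 min, while spending grey's whole partner B on it would reach 19.7%. Some of that gap of 0.0114 M may be partner B still unused at that time, but I read the rest as a second taker, and I assume that each partner A costs one partner B.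

So the number to hold is the demand D, the partner B claimed by the substrate and partner A charges together: 0.104 M. On this budget, with the substrate and partner A charges as they stand here, partner B is the limiting reagent below D. Above D, I take the spare F, the charge minus D, to be free to attack what the flask is building.

Monday's falls short of D by 0.0437 M. Saturday's has F = 0.0463 M, and Wednesday's has F = 0.146 M. I commit to a shape and no figures: the row rises, then falls, with its top at Saturday's.

The forecast gives 17%, 20% and 13%, so its row rises, then falls; at the highest charge it says “the side reaction dominates”.

The flask gives 11.4%, 17.9% and 7.09%, so the row rises, then falls.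

substrate + partner B → open intermediate (k = 0.414 M⁻¹ s⁻¹); partner B + partner A → second intermediate (k = 0.0783 M⁻¹ s⁻¹); open intermediate + second intermediate → target (k = 0.166 M⁻¹ s⁻¹); 2 second intermediate → homo product (k = 0.214 M⁻¹ s⁻¹); partner B + target → over-reaction product (k = 0.0689 M⁻¹ s⁻¹) It turns at 0.12 M, above D. Without the over-reaction step, Wednesday's target stands at 40.2%. Taking F as a steady partner B makes that loss pseudo-first-order, with a time constant equal to the inverse of 0.0689 M⁻¹ s⁻¹ times F: 5.22 min for Saturday's and 1.66 min for Wednesday's, against a run of 6.0 min.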